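**Retrosynthetic overview**

1. Target 33 is a (2S)-flavanone whose only stereocentre is C2. It is reached in one acid step from its tetrakis(methoxymethyl) ether 32.
2. Ring C of 32 is cut at two bonds at once, O1–C8a and C4–C4a, giving aryne 29 (stored as ortho-silylaryl triflate 15) and the (S)-β-silyloxy N-methoxy-N-methylamide 27. The strategy rests on one feature: O1 and C4 of ring C are bonded to the neighbouring ring A carbons C8a and C4a, and the C5 oxygen sits on the carbon next to C4a, so the aryne takes the alkoxide at C8a and carries the carbanion at C4a.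
3. Triflate 15 comes from 5-bromoresorcinol (1) through phenol 10, whose mirror plane makes its two ortho positions identical, so only the 6-prenyl pattern can result. The sequence is C–Br to C–OH exchange, silyl capping, metalation/prenylation between the two acetal oxygens, ortho-bromination, retro-Brook shift and triflation.
4. Amide 27 comes from 4,6-dibromoresorcinol (16) by two successive bromine–lithium exchanges (prenyl, then CO2), C-acylation of the enolate of N-methoxy-N-methylacetamide (22), asymmetric transfer hydrogenation of keto amide 25 (sets C2) and O-silylation.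
5. Rings A and B are bought as benzene rings; ring C is the only ring formed (step 14). An amide instead of an ester and a silyl ether instead of the free carbinol are used so that the aryl anion meets no proton source and the base-sensitive ketone appears only on buffered work-up.

Key step: step 14

Assumption: silyl ether 27 is moisture-sensitive and is taken into step 14 directly after a non-aqueous work-up; flavanone numbering (O1, C2–C4, C4a, C5–C8, C8a, ring B primed) is used for 30–33.

**Route**

Step 1
Reactants: 1 5-bromobenzene-1,3-diol (5-bromoresorcinol)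
Product: 2 1-bromo-3,5-bis(methoxymethoxy)benzene
Conditions: MOMCl (2.6 equiv), iPr2NEt (3 equiv), CH2Cl2, 0 °C to rt
Reagents that add atoms: chloromethyl methyl ether, COCCl
Why: Double O-alkylation of the phenols (Williamson-type methoxymethyl ether formation) under a hindered amine base should proceed cleanly, and the aryl bromide is inert to it.

Step 2
Reactants: 2 1-bromo-3,5-bis(methoxymethoxy)benzene
Product: 5 3,5-bis(methoxymethoxy)phenol, via aryllithium 3 (not isolated), via lithium arylborate 4 (not isolated)
Conditions: n-BuLi (1.1 equiv), THF, −78 °C; B(OMe)3, −78 °C to rt; AcOH, 30% H2O2, 0 °C to rt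
Reagents that add atoms: hydrogen peroxide, OO
Why: Bromine–lithium exchange followed by borylation and oxidation of the arylborate (1,2-shift of the aryl group from boron to oxygen) should turn C–Br into C–OH while the acetals, stable to base and to acetic acid, stay in place.

Step 3
Reactants: 5 3,5-bis(methoxymethoxy)phenol
Product: 6 [3,5-bis(methoxymethoxy)phenoxy]tri(propan-2-yl)silane
Conditions: iPr3SiCl, imidazole, DMF, rt
Reagents that add atoms: chlorotri(propan-2-yl)silane, CC(C)[Si](Cl)(C(C)C)C(C)C
Why: Imidazole-promoted O-silylation should cap the phenol with a bulky group that withstands butyllithium and does not coordinate lithium, so that it cannot direct the next metalation.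

Step 4
Reactants: 6 [3,5-bis(methoxymethoxy)phenoxy]tri(propan-2-yl)silane; 7 1-bromo-3-methylbut-2-ene (prenyl bromide)
Product: 9 [3,5-bis(methoxymethoxy)-4-(3-methylbut-2-en-1-yl)phenoxy]tri(propan-2-yl)silane, via aryllithium 8 (not isolated)
Conditions: n-BuLi (1.2 equiv), THF, 0 °C; CuBr·SMe2 (10 mol%), 7, −78 °C to rt
Reagents that add atoms: none
Why: Directed ortho-metalation should take place only at the carbon flanked by the two chelating methoxymethoxy groups, and copper-catalysed allylic substitution of prenyl bromide by aryllithium 8 at its primary carbon (SN2 mode) should give the linear prenyl arene.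

Step 5
Reactants: 9 [3,5-bis(methoxymethoxy)-4-(3-methylbut-2-en-1-yl)phenoxy]tri(propan-2-yl)silane
Product: 10 3,5-bis(methoxymethoxy)-4-(3-methylbut-2-en-1-yl)phenol
Conditions: Bu4NF, AcOH, THF, 0 °C to rt
Reagents that add atoms: none
Why: Fluoride-induced desilylation, driven by the Si–F bond and buffered with acetic acid, should free the phenol without touching acetals or olefin.

Step 6
Reactants: 10 3,5-bis(methoxymethoxy)-4-(3-methylbut-2-en-1-yl)phenol
Product: 11 2-bromo-3,5-bis(methoxymethoxy)-4-(3-methylbut-2-en-1-yl)phenol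
Conditions: NBS (1.0 equiv), CH2Cl2, −78 °C
Reagents that add atoms: N-bromosuccinimide, O=C1CCC(=O)N1Br
Why: Electrophilic aromatic bromination should go ortho to the free phenol, where the two open positions are equivalent through the mirror plane of 10 and the para position is blocked, and the low temperature should keep NBS away from the trisubstituted olefin.

Step 7
Reactants: 11 2-bromo-3,5-bis(methoxymethoxy)-4-(3-methylbut-2-en-1-yl)phenol
Product: 15 3,5-bis(methoxymethoxy)-4-(3-methylbut-2-en-1-yl)-2-(trimethylsilyl)phenyl trifluoromethanesulfonate, via aryl silyl ether 12 (not isolated), via aryllithium 13 (not isolated), via lithium phenolate 14 (not isolated)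
Conditions: (Me3Si)2NH, THF, 65 °C, then evaporation; n-BuLi (1.1 equiv), THF, −78 °C; Tf2O, −78 °C
Reagents that add atoms: hexamethyldisilazane, C[Si](C)(C)N[Si](C)(C)C; trifluoromethanesulfonic anhydride, O=S(=O)(OS(=O)(=O)C(F)(F)F)C(F)(F)F
Why: O-Silylation, bromine–lithium exchange, 1,3 oxygen-to-carbon silyl shift (retro-Brook rearrangement) and O-triflation of the resulting phenolate make up the standard one-flask route from an ortho-bromophenol to an ortho-silylaryl triflate, and exchange at −78 °C should outrun deprotonation of the benzylic–allylic methylene.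

Step 8
Reactants: 16 4,6-dibromobenzene-1,3-diol (4,6-dibromoresorcinol)
Product: 17 1,5-dibromo-2,4-bis(methoxymethoxy)benzene
Conditions: MOMCl (2.6 equiv), iPr2NEt (3 equiv), CH2Cl2, 0 °C to rt
Reagents that add atoms: chloromethyl methyl ether, COCCl
Why: The same Williamson-type methoxymethyl ether formation as in step 1 should protect both phenols and leave the two aryl bromides untouched.

Step 9
Reactants: 17 1,5-dibromo-2,4-bis(methoxymethoxy)benzene; 7 1-bromo-3-methylbut-2-ene (prenyl bromide)
Product: 19 1-bromo-2,4-bis(methoxymethoxy)-5-(3-methylbut-2-en-1-yl)benzene, via aryllithium 18 (not isolated)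
Conditions: n-BuLi (1.05 equiv), THF, −78 °C; CuBr·SMe2 (10 mol%), 7, −78 to 0 °C
Reagents that add atoms: none
Why: One bromine–lithium exchange should stop at the mono-lithio stage because the two bromines are equivalent and a second exchange on the already metalated ring is slow, and copper-catalysed allylic substitution then installs the prenyl group as in step 4.

Step 10
Reactants: 19 1-bromo-2,4-bis(methoxymethoxy)-5-(3-methylbut-2-en-1-yl)benzene
Product: 21 2,4-bis(methoxymethoxy)-5-(3-methylbut-2-en-1-yl)benzoic acid, via aryllithium 20 (not isolated)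
Conditions: n-BuLi (1.1 equiv), THF, −78 °C; CO2, −78 °C to rt; 1 M HCl to pH 4, 0 °C
Reagents that add atoms: carbon dioxide, O=C=O
Why: Bromine–lithium exchange and carboxylation of the aryllithium should give the benzoic acid, with a cold, mildly acidic work-up that spares the acetals.

Step 11
Reactants: 21 2,4-bis(methoxymethoxy)-5-(3-methylbut-2-en-1-yl)benzoic acid; 22 N-methoxy-N-methylacetamide
Product: 25 3-[2,4-bis(methoxymethoxy)-5-(3-methylbut-2-en-1-yl)phenyl]-N-methoxy-N-methyl-3-oxopropanamide, via acyl imidazole 23 (not isolated), via lithium enolate 24 (not isolated)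
Conditions: 21, 1,1'-carbonyldiimidazole, THF, rt; added to 22 (3.3 equiv) and LiN(iPr)2 (3.3 equiv), THF, −78 to −40 °C; AcOH
Reagents that add atoms: none
Why: Activation of the acid as its acyl imidazole and crossed Claisen-type C-acylation of the lithium enolate of the acetamide should give the β-keto amide, the excess enolate absorbing the imidazole N–H and the acidic product.

Step 12
Reactants: 25 3-[2,4-bis(methoxymethoxy)-5-(3-methylbut-2-en-1-yl)phenyl]-N-methoxy-N-methyl-3-oxopropanamide
Product: 26 (3S)-3-[2,4-bis(methoxymethoxy)-5-(3-methylbut-2-en-1-yl)phenyl]-3-hydroxy-N-methoxy-N-methylpropanamide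
Conditions: RuCl[(S,S)-TsDPEN](p-cymene) (1 mol%), HCO2H/Et3N (1:1), DMF, 35 °C
Reagents that add atoms: none
Why: In this Noyori asymmetric transfer hydrogenation the (S,S)-configured catalyst should deliver hydride to the Re face of the aryl ketone, the aryl ring being placed by its CH–π contact with the p-cymene ligand, which sets the future C2 as S while olefins, acetals and the amide stay inert.

Step 13
Reactants: 26 (3S)-3-[2,4-bis(methoxymethoxy)-5-(3-methylbut-2-en-1-yl)phenyl]-3-hydroxy-N-methoxy-N-methylpropanamide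
Product: 27 (3S)-3-[2,4-bis(methoxymethoxy)-5-(3-methylbut-2-en-1-yl)phenyl]-N-methoxy-N-methyl-3-[(trimethylsilyl)oxy]propanamide
Conditions: Me3SiCl, imidazole, CH2Cl2, 0 °C; filtration under argon and evaporation, no aqueous work-up
Reagents that add atoms: chlorotrimethylsilane, C[Si](C)(C)Cl
Why: Imidazole-promoted O-silylation should mask the carbinol as a fluoride-labile trimethylsilyl ether, so that the alkoxide can later be released without any proton source.

Step 14
Reactants: 15 3,5-bis(methoxymethoxy)-4-(3-methylbut-2-en-1-yl)-2-(trimethylsilyl)phenyl trifluoromethanesulfonate; 27 (3S)-3-[2,4-bis(methoxymethoxy)-5-(3-methylbut-2-en-1-yl)phenyl]-N-methoxy-N-methyl-3-[(trimethylsilyl)oxy]propanamide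
Product: 32 (2S)-2-[2,4-bis(methoxymethoxy)-5-(3-methylbut-2-en-1-yl)phenyl]-5,7-bis(methoxymethoxy)-6-(3-methylbut-2-en-1-yl)-2,3-dihydro-4H-chromen-4-one, via potassium alkoxide 28 (not isolated), via aryne 29 (not isolated), via aryl potassium adduct 30 (not isolated), via hemiaminal alkoxide 31 (not isolated)
Conditions: 27, KF (3 equiv), 18-crown-6 (3 equiv), THF, 0 °C; 15 (1.4 equiv) added over 2 h, 0 °C to rt; AcOH, −40 °C, then pH 7 buffer
Reagents that add atoms: none
Why: Proposed new method: fluoride removes the O-silyl group of 27 to give the proton-free alkoxide 28 and induces 1,2-elimination of silane and triflate from 15 to aryne 29; 28 adds to the aryne carbon remote from the C5 methoxymethoxy group (O1–C8a bond), which places the carbanion of 30 at C4a beside that oxygen, and this carbanion attacks the amide carbonyl (C4–C4a bond) to close ring C by a 6-exo-trig addition, the adduct being expected to persist as hemiaminal alkoxide 31 until the buffered quench releases the ketone. The closest known reactions are the fluoride-induced annulation of arynes with methyl salicylates to xanthones and the insertion of arynes into amide N–C(O) bonds such as those of β-lactams. No lasting stereocentre is created: C2 comes from 27 with its C–O bond intact and keeps the S configuration, and the C4 hemiaminal centre of 31 disappears on work-up. The step needs regioselective capture of the aryne, secured by the inductive polarisation and the bulk of the flanking C5 alkoxy group, and acylation faster than protonation, secured by the silyl-masked alkoxide in THF; the weakly acidic amide α-hydrogens should hold back retro-aldol cleavage and β-elimination, and storage as 31 should keep the chromanone, which base would open to the chalcone, out of the basic medium.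

Step 15
Reactants: 32 (2S)-2-[2,4-bis(methoxymethoxy)-5-(3-methylbut-2-en-1-yl)phenyl]-5,7-bis(methoxymethoxy)-6-(3-methylbut-2-en-1-yl)-2,3-dihydro-4H-chromen-4-one
Product: 33 (2S)-2-[2,4-dihydroxy-5-(3-methylbut-2-en-1-yl)phenyl]-5,7-dihydroxy-6-(3-methylbut-2-en-1-yl)-2,3-dihydro-4H-chromen-4-one
Conditions: 3 M aq. HCl, MeOH, 40 °C
Reagents that add atoms: none
Why: Acid-catalysed solvolysis of the four aryl methoxymethyl acetals in methanol should free the phenols, the mild acid and moderate temperature being chosen to leave the prenyl groups uncyclised and ring C, stabilised by the hydrogen bond from the new 5-OH to the C4 carbonyl, closed.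

**Compound list**

1 | 5-bromobenzene-1,3-diol (5-bromoresorcinol) | Oc1cc(O)cc(Br)c1 | starting material
2 | 1-bromo-3,5-bis(methoxymethoxy)benzene | COCOc1cc(Br)cc(OCOC)c1 | intermediate
3 | [3,5-bis(methoxymethoxy)phenyl]lithium | [Li]c1cc(OCOC)cc(OCOC)c1 | intermediate
4 | lithium [3,5-bis(methoxymethoxy)phenyl]trimethoxyborate | [Li+].CO[B-](OC)(OC)c1cc(OCOC)cc(OCOC)c1 | intermediate
5 | 3,5-bis(methoxymethoxy)phenol | COCOc1cc(O)cc(OCOC)c1 | intermediate
6 | [3,5-bis(methoxymethoxy)phenoxy]tri(propan-2-yl)silane | COCOc1cc(O[Si](C(C)C)(C(C)C)C(C)C)cc(OCOC)c1 | intermediate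
7 | 1-bromo-3-methylbut-2-ene (prenyl bromide) | CC(C)=CCBr | starting material
8 | [2,6-bis(methoxymethoxy)-4-{[tri(propan-2-yl)silyl]oxy}phenyl]lithium | [Li]c1c(OCOC)cc(O[Si](C(C)C)(C(C)C)C(C)C)cc1OCOC | intermediate
9 | [3,5-bis(methoxymethoxy)-4-(3-methylbut-2-en-1-yl)phenoxy]tri(propan-2-yl)silane | COCOc1cc(O[Si](C(C)C)(C(C)C)C(C)C)cc(OCOC)c1CC=C(C)C | intermediate
10 | 3,5-bis(methoxymethoxy)-4-(3-methylbut-2-en-1-yl)phenol | COCOc1cc(O)cc(OCOC)c1CC=C(C)C | intermediate
11 | 2-bromo-3,5-bis(methoxymethoxy)-4-(3-methylbut-2-en-1-yl)phenol | COCOc1cc(O)c(Br)c(OCOC)c1CC=C(C)C | intermediate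
12 | [2-bromo-3,5-bis(methoxymethoxy)-4-(3-methylbut-2-en-1-yl)phenoxy]trimethylsilane | COCOc1cc(O[Si](C)(C)C)c(Br)c(OCOC)c1CC=C(C)C | intermediate
13 | {2,4-bis(methoxymethoxy)-3-(3-methylbut-2-en-1-yl)-6-[(trimethylsilyl)oxy]phenyl}lithium | [Li]c1c(O[Si](C)(C)C)cc(OCOC)c(CC=C(C)C)c1OCOC | intermediate
14 | lithium 3,5-bis(methoxymethoxy)-4-(3-methylbut-2-en-1-yl)-2-(trimethylsilyl)phenolate | [Li+].[O-]c1cc(OCOC)c(CC=C(C)C)c(OCOC)c1[Si](C)(C)C | intermediate
15 | 3,5-bis(methoxymethoxy)-4-(3-methylbut-2-en-1-yl)-2-(trimethylsilyl)phenyl trifluoromethanesulfonate | COCOc1cc(OS(=O)(=O)C(F)(F)F)c([Si](C)(C)C)c(OCOC)c1CC=C(C)C | intermediate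
16 | 4,6-dibromobenzene-1,3-diol (4,6-dibromoresorcinol) | Oc1cc(O)c(Br)cc1Br | starting material
17 | 1,5-dibromo-2,4-bis(methoxymethoxy)benzene | COCOc1cc(OCOC)c(Br)cc1Br | intermediate
18 | [5-bromo-2,4-bis(methoxymethoxy)phenyl]lithium | [Li]c1cc(Br)c(OCOC)cc1OCOC | intermediate
19 | 1-bromo-2,4-bis(methoxymethoxy)-5-(3-methylbut-2-en-1-yl)benzene | COCOc1cc(OCOC)c(CC=C(C)C)cc1Br | intermediate
20 | [2,4-bis(methoxymethoxy)-5-(3-methylbut-2-en-1-yl)phenyl]lithium | [Li]c1cc(CC=C(C)C)c(OCOC)cc1OCOC | intermediate
21 | 2,4-bis(methoxymethoxy)-5-(3-methylbut-2-en-1-yl)benzoic acid | COCOc1cc(OCOC)c(CC=C(C)C)cc1C(=O)O | intermediate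
22 | N-methoxy-N-methylacetamide | CC(=O)N(C)OC | starting material
23 | [2,4-bis(methoxymethoxy)-5-(3-methylbut-2-en-1-yl)phenyl](1H-imidazol-1-yl)methanone | COCOc1cc(OCOC)c(CC=C(C)C)cc1C(=O)n1ccnc1 | intermediate
24 | lithium 1-[methoxy(methyl)amino]ethen-1-olate | [Li+].[O-]C(=C)N(C)OC | intermediate
25 | 3-[2,4-bis(methoxymethoxy)-5-(3-methylbut-2-en-1-yl)phenyl]-N-methoxy-N-methyl-3-oxopropanamide | COCOc1cc(OCOC)c(CC=C(C)C)cc1C(=O)CC(=O)N(C)OC | intermediate
26 | (3S)-3-[2,4-bis(methoxymethoxy)-5-(3-methylbut-2-en-1-yl)phenyl]-3-hydroxy-N-methoxy-N-methylpropanamide | CON(C)C(=O)C[C@H](O)c1cc(CC=C(C)C)c(OCOC)cc1OCOC | intermediate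
27 | (3S)-3-[2,4-bis(methoxymethoxy)-5-(3-methylbut-2-en-1-yl)phenyl]-N-methoxy-N-methyl-3-[(trimethylsilyl)oxy]propanamide | CON(C)C(=O)C[C@H](O[Si](C)(C)C)c1cc(CC=C(C)C)c(OCOC)cc1OCOC | intermediate
28 | potassium (1S)-1-[2,4-bis(methoxymethoxy)-5-(3-methylbut-2-en-1-yl)phenyl]-3-[methoxy(methyl)amino]-3-oxopropan-1-olate | [K+].CON(C)C(=O)C[C@H]([O-])c1cc(CC=C(C)C)c(OCOC)cc1OCOC | intermediate
29 | 3,5-bis(methoxymethoxy)-4-(3-methylbut-2-en-1-yl)benzyne (1,2-didehydrobenzene) | COCOC1=CC#CC(OCOC)=C1CC=C(C)C | intermediate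
30 | [2-({(1S)-1-[2,4-bis(methoxymethoxy)-5-(3-methylbut-2-en-1-yl)phenyl]-3-[methoxy(methyl)amino]-3-oxopropyl}oxy)-4,6-bis(methoxymethoxy)-5-(3-methylbut-2-en-1-yl)phenyl]potassium | CON(C)C(=O)C[C@H](Oc1cc(OCOC)c(CC=C(C)C)c(OCOC)c1[K])c1cc(CC=C(C)C)c(OCOC)cc1OCOC | intermediate
31 | potassium (2S)-2-[2,4-bis(methoxymethoxy)-5-(3-methylbut-2-en-1-yl)phenyl]-4-[methoxy(methyl)amino]-5,7-bis(methoxymethoxy)-6-(3-methylbut-2-en-1-yl)-3,4-dihydro-2H-chromen-4-olate (either configuration at C4) | [K+].COCOc1cc(OCOC)c(CC=C(C)C)cc1[C@@H]1CC([O-])(N(C)OC)c2c(OCOC)c(CC=C(C)C)c(OCOC)cc2O1 | intermediate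
32 | (2S)-2-[2,4-bis(methoxymethoxy)-5-(3-methylbut-2-en-1-yl)phenyl]-5,7-bis(methoxymethoxy)-6-(3-methylbut-2-en-1-yl)-2,3-dihydro-4H-chromen-4-one | COCOc1cc(OCOC)c(CC=C(C)C)cc1[C@@H]1CC(=O)c2c(OCOC)c(CC=C(C)C)c(OCOC)cc2O1 | intermediate
33 | (2S)-2-[2,4-dihydroxy-5-(3-methylbut-2-en-1-yl)phenyl]-5,7-dihydroxy-6-(3-methylbut-2-en-1-yl)-2,3-dihydro-4H-chromen-4-one | CC(C)=CCc1cc([C@@H]2CC(=O)c3c(cc(O)c(CC=C(C)C)c3O)O2)c(O)cc1O | target

**Step count and risks**

Total step count: 15. Longest linear sequence: 9 steps (steps 1–7, 14, 15).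

Steps most likely to fail:

1. Step 14 (aryne annulation).
   - What may go wrong: the aryl anion may be protonated before it reaches the amide carbonyl, which would leave an open aryl ether. The naked alkoxide may fragment by retro-aldol cleavage or eliminate. The aryne may be consumed by fluoride or by an ene reaction with a prenyl group. If the hemiaminal alkoxide collapses in the flask, base-induced opening of ring C to the chalcone would erase the C2 configuration.
   - Fallback (known chemistry: aryl addition to the amide, then Mitsunobu ring closure with inversion): it sets out from 25 and 11 and returns at 32. Keto amide 25 would be reduced under the conditions of step 12 with the enantiomeric catalyst RuCl[(R,R)-TsDPEN](p-cymene) to (3R)-3-[2,4-bis(methoxymethoxy)-5-(3-methylbut-2-en-1-yl)phenyl]-3-hydroxy-N-methoxy-N-methylpropanamide F1. F1 would be converted to its magnesium alkoxide with i-PrMgCl and treated at −78 °C with the dianion made from bromophenol 11 and two equivalents of n-BuLi (phenol deprotonation, then bromine–lithium exchange). A single addition to the N-methoxy-N-methylamide should give, after work-up, (3R)-3-[2,4-bis(methoxymethoxy)-5-(3-methylbut-2-en-1-yl)phenyl]-3-hydroxy-1-[6-hydroxy-2,4-bis(methoxymethoxy)-3-(3-methylbut-2-en-1-yl)phenyl]propan-1-one F2. Intramolecular Mitsunobu etherification of F2 (PPh3, diisopropyl azodicarboxylate, THF, 0 °C) should close ring C by SN2 displacement at the carbinol carbon with inversion, giving 32 with the 2S configuration.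

2. Step 15 (global deprotection).
   - What may go wrong: under protic acid a prenyl side chain may cyclise onto a neighbouring freed phenol (dimethylchroman formation). Reversible opening at C2, by ionisation of the benzylic C–O bond helped by the 2',4'-dioxygenated ring B or through the enol, may erode the enantiomeric purity.
   - Fallback (aprotic acetal-to-silyl ether exchange in place of acid solvolysis): it sets out from 32 and returns at 33. Me3SiOTf and 2,2'-bipyridyl in CH2Cl2/MeCN at 0 °C should convert the four aryl methoxymethyl ethers into (2S)-2-{2,4-bis[(trimethylsilyl)oxy]-5-(3-methylbut-2-en-1-yl)phenyl}-6-(3-methylbut-2-en-1-yl)-5,7-bis[(trimethylsilyl)oxy]-2,3-dihydro-4H-chromen-4-one F3, the methoxymethyl cation being taken up by the bipyridyl. Neutral hydrolysis of F3 in aqueous THF at rt should then give 33.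

3. Step 6 (ortho-bromination).
   - What may go wrong: NBS may attack the electron-rich trisubstituted double bond, or both ortho positions may be brominated.
   - Fallback (carbamate-directed ortho-silylation, no electrophilic halogen): it sets out from 10 and returns at 15, bypassing steps 6 and 7. Phenol 10 and isopropyl isocyanate (Et3N cat., CH2Cl2) should give 3,5-bis(methoxymethoxy)-4-(3-methylbut-2-en-1-yl)phenyl propan-2-ylcarbamate F4. In-situ N-silylation (t-BuMe2SiOTf, TMEDA), ortho-lithiation with n-BuLi/TMEDA at −78 °C between the carbamate and the acetal oxygen, and quenching with Me3SiCl should give 3,5-bis(methoxymethoxy)-4-(3-methylbut-2-en-1-yl)-2-(trimethylsilyl)phenyl propan-2-ylcarbamate F5. Cleavage of the carbamate with Et2NH/DBU in MeCN at 40 °C and triflation of the phenolate in the same flask with PhNTf2 should give 15.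

**Further compounds**

F1 | step 14 | (3R)-3-[2,4-bis(methoxymethoxy)-5-(3-methylbut-2-en-1-yl)phenyl]-3-hydroxy-N-methoxy-N-methylpropanamide | CON(C)C(=O)C[C@@H](O)c1cc(CC=C(C)C)c(OCOC)cc1OCOC
F2 | step 14 | (3R)-3-[2,4-bis(methoxymethoxy)-5-(3-methylbut-2-en-1-yl)phenyl]-3-hydroxy-1-[6-hydroxy-2,4-bis(methoxymethoxy)-3-(3-methylbut-2-en-1-yl)phenyl]propan-1-one | COCOc1cc(OCOC)c(CC=C(C)C)cc1[C@H](O)CC(=O)c1c(O)cc(OCOC)c(CC=C(C)C)c1OCOC
F3 | step 15 | (2S)-2-{2,4-bis[(trimethylsilyl)oxy]-5-(3-methylbut-2-en-1-yl)phenyl}-6-(3-methylbut-2-en-1-yl)-5,7-bis[(trimethylsilyl)oxy]-2,3-dihydro-4H-chromen-4-one | C[Si](C)(C)Oc1cc(O[Si](C)(C)C)c(CC=C(C)C)cc1[C@@H]1CC(=O)c2c(O[Si](C)(C)C)c(CC=C(C)C)c(O[Si](C)(C)C)cc2O1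
F4 | step 6 | 3,5-bis(methoxymethoxy)-4-(3-methylbut-2-en-1-yl)phenyl propan-2-ylcarbamate | COCOc1cc(OC(=O)NC(C)C)cc(OCOC)c1CC=C(C)C
F5 | step 6 | 3,5-bis(methoxymethoxy)-4-(3-methylbut-2-en-1-yl)-2-(trimethylsilyl)phenyl propan-2-ylcarbamate | COCOc1cc(OC(=O)NC(C)C)c([Si](C)(C)C)c(OCOC)c1CC=C(C)C
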